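**Retrosynthetic overview**
- The pyran ring B and the C4a–C4 bond are made together, late, by a Pd/Cu alkynylative oxa-annulation of a core enol triflate (free CH2OH) with a terminal dienyne side chain; one acid step then removes the acetonide and the TBS ether.
- The core triflate comes from a 2-chloro-1,3-dione, made by a transannular Claisen ring switch of a keto δ-lactone; the lactone oxygen is released as the C1 hydroxyl that later closes ring B.
- The keto δ-lactone comes from OsO4 dihydroxylation (C7, C8) of an RCM-derived pentenolide, built on an Ir-catalysed C–H (hydroxymethyl)allylation of ethanol (C8a).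
- The dienyne comes from hydrozirconation/Negishi coupling of a methyl alkyne with an (E)-chloroenyne linchpin; C5′ comes from Ru–BINAP hydrogenation of α-methylene-γ-butyrolactone.
- Ring order: temporary δ-lactone, then carbocycle ring A, then pyran ring B.

Assumption: core atoms are labelled C1–C8a and side-chain atoms C1′–C7′ as in the isochromene numbering of the target; the sense of induction in steps 1 and 13 is assigned by analogy with reported cases, and the mirror-image ligand is used if the antipode forms.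

**Core (steps 1–11)**

Step 1
Reactants: 1 ethanol; 2 4-vinyl-1,3-dioxolan-2-one (vinyl ethylene carbonate, racemic)
Product: 3 (2R,3R)-2-vinylbutane-1,3-diol
Conditions: [Ir(cod)Cl]2 (2.5 mol %), (S)-SEGPHOS (5 mol %), 4-cyano-3-nitrobenzoic acid (10 mol %), K3PO4 (5 mol %), 1 (3 equiv), THF, 90 °C, sealed tube
Reagents that add atoms: none
Why: Krische transfer-hydrogenative carbonyl (hydroxymethyl)allylation: iridium dehydrogenates ethanol at its carbinol C–H, ionises 2 with loss of CO2 to an (E)-σ-allyl iridium, and a closed chair transition state gives the anti diol, with the future C8a set by the chiral ligand.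

Step 2
Reactants: 3 (2R,3R)-2-vinylbutane-1,3-diol; 4 methacryloyl chloride
Product: 5 (2R,3R)-3-hydroxy-2-vinylbutyl 2-methylprop-2-enoate
Conditions: 4 (1.05 equiv), 2,4,6-collidine, CH2Cl2, −78 °C
Reagents that add atoms: none
Why: Chemoselective acylation: with a weak hindered base at low temperature the primary hydroxyl reacts far faster than the branched secondary one.

Step 3
Reactants: 5 (2R,3R)-3-hydroxy-2-vinylbutyl 2-methylprop-2-enoate
Product: 6 (2R,3R)-3-(triethylsilyloxy)-2-vinylbutyl 2-methylprop-2-enoate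
Conditions: TESOTf, 2,6-lutidine, CH2Cl2, −78 °C
Reagents that add atoms: triethylsilyl triflate CC[Si](CC)(CC)OS(=O)(=O)C(F)(F)F
Why: Fast, non-equilibrating silylation of the secondary alcohol prevents acyl migration and masks the future C4a ketone (silyl ether protection).

Step 4
Reactants: 6 (2R,3R)-3-(triethylsilyloxy)-2-vinylbutyl 2-methylprop-2-enoate
Product: 7 (5R)-3-methyl-5-[(1R)-1-(triethylsilyloxy)ethyl]-5,6-dihydro-2H-pyran-2-one
Conditions: (H2IMes)(PCy3)Cl2Ru=CHPh (second-generation Grubbs catalyst, 5 mol %), toluene (5 mM), 80 °C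
Reagents that add atoms: none
Why: Ring-closing metathesis of the methacrylate onto the vinyl group closes the pentenolide with loss of ethene; the ring enforces the cis alkene needed for the later cis-diol and leaves the allylic stereocenter untouched.

Step 5
Reactants: 7 (5R)-3-methyl-5-[(1R)-1-(triethylsilyloxy)ethyl]-5,6-dihydro-2H-pyran-2-one
Product: 8 (3R,4R,5S)-3,4-dihydroxy-3-methyl-5-[(1R)-1-(triethylsilyloxy)ethyl]tetrahydro-2H-pyran-2-one
Conditions: OsO4 (5 mol %), NMO, MeSO2NH2, acetone/H2O (4:1), rt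
Reagents that add atoms: N-methylmorpholine N-oxide C[N+]1([O-])CCOCC1; water O
Why: Upjohn syn-dihydroxylation occurs on the lactone face anti to the bulky allylic side chain, setting C7 and C8 as a cis-diol trans to the future C4a carbon, which becomes cis to the CH2O group once the ring is switched.

Step 6
Reactants: 8 (3R,4R,5S)-3,4-dihydroxy-3-methyl-5-[(1R)-1-(triethylsilyloxy)ethyl]tetrahydro-2H-pyran-2-one
Product: 9 (3aR,7S,7aR)-2,2,3a-trimethyl-7-[(1R)-1-(triethylsilyloxy)ethyl]tetrahydro-4H-[1,3]dioxolo[4,5-c]pyran-4-one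
Conditions: 2-methoxypropene, PPTS (cat.), CH2Cl2, 0 °C
Reagents that add atoms: 2-methoxypropene COC(C)=C
Why: Kinetic acetalisation of the cis-1,2-diol with an enol ether gives the cis-fused dioxolane under conditions too mild to cleave the TES ether (acetonide protection).

Step 7
Reactants: 9 (3aR,7S,7aR)-2,2,3a-trimethyl-7-[(1R)-1-(triethylsilyloxy)ethyl]tetrahydro-4H-[1,3]dioxolo[4,5-c]pyran-4-one
Product: 10 (3aR,7R,7aR)-7-[(1R)-1-hydroxyethyl]-2,2,3a-trimethyltetrahydro-4H-[1,3]dioxolo[4,5-c]pyran-4-one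
Conditions: HF·pyridine, pyridine, THF, 0 °C
Reagents that add atoms: none
Why: Buffered fluoride desilylation removes the secondary TES ether while the lactone and acetonide stay intact.

Step 8
Reactants: 10 (3aR,7R,7aR)-7-[(1R)-1-hydroxyethyl]-2,2,3a-trimethyltetrahydro-4H-[1,3]dioxolo[4,5-c]pyran-4-one
Product: 11 (3aR,7S,7aR)-7-acetyl-2,2,3a-trimethyltetrahydro-4H-[1,3]dioxolo[4,5-c]pyran-4-one
Conditions: Dess–Martin periodinane, CH2Cl2, 0 °C to rt
Reagents that add atoms: none
Why: Dess–Martin oxidation is near-neutral, so the methyl ketone forms without epimerising the now α-acidic C8a or eliminating the β-alkoxy group.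

Step 9
Reactants: 11 (3aR,7S,7aR)-7-acetyl-2,2,3a-trimethyltetrahydro-4H-[1,3]dioxolo[4,5-c]pyran-4-one
Product: 12 (3aR,7S,7aR)-7-(hydroxymethyl)-2,2,3a-trimethyltetrahydrobenzo[d][1,3]dioxole-4,6-dione
Conditions: LiN(SiMe3)2 (2.3 equiv), THF, −78 to −20 °C (ketone added to base); then AcOH
Reagents that add atoms: none
Why: Transannular Claisen condensation: the kinetic methyl enolate attacks the lactone carbonyl (no α-hydrogen on that side) through a 2-oxabicyclo[2.2.2]octane tetrahedral intermediate, whose collapse expels the C1 alkoxide, and 1,3-diketonate formation makes the ring switch irreversible without touching a stereocenter.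

Step 10
Reactants: 12 (3aR,7S,7aR)-7-(hydroxymethyl)-2,2,3a-trimethyltetrahydrobenzo[d][1,3]dioxole-4,6-dione
Product: 13 (3aR,7S,7aR)-5-chloro-6-hydroxy-7-(hydroxymethyl)-2,2,3a-trimethyl-7,7a-dihydrobenzo[d][1,3]dioxol-4(3aH)-one (2-chloro-1,3-dione, drawn as one enol tautomer)
Conditions: NCS (1.0 equiv), CH2Cl2, 0 °C
Reagents that add atoms: N-chlorosuccinimide O=C1CCC(=O)N1Cl
Why: Electrophilic α-chlorination of the enolised 1,3-dione occurs only at C5, the carbon between the two carbonyls.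

Step 11
Reactants: 13 (3aR,7S,7aR)-5-chloro-6-hydroxy-7-(hydroxymethyl)-2,2,3a-trimethyl-7,7a-dihydrobenzo[d][1,3]dioxol-4(3aH)-one
Product: 14 (3aR,4S,7aR)-6-chloro-4-(hydroxymethyl)-2,2,7a-trimethyl-7-oxo-3a,4,7,7a-tetrahydrobenzo[d][1,3]dioxol-5-yl trifluoromethanesulfonate
Conditions: N-(5-chloropyridin-2-yl)-bis(trifluoromethanesulfonyl)imide (Comins' reagent, 1.05 equiv), i-Pr2NEt (1.1 equiv), CH2Cl2, −20 to 0 °C
Reagents that add atoms: Comins' reagent Clc1ccc(nc1)N(S(=O)(=O)C(F)(F)F)S(=O)(=O)C(F)(F)F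
Why: Regioselective enol triflation: the diketonate is sulfonylated at the C4a oxygen, flanked by a CH that can turn its substituent axial, and not at the C6 oxygen next to the quaternary C7, and the imide reagent spares the neutral primary alcohol.

**Linchpin (step 12)**

Step 12
Reactants: 15 (E)-1,2-dichloroethene; 16 ethynyltrimethylsilane
Product: 17 (E)-(4-chlorobut-3-en-1-yn-1-yl)trimethylsilane
Conditions: Pd(PPh3)4 (2 mol %), CuI (5 mol %), n-BuNH2, 15 (5 equiv), Et2O, rt
Reagents that add atoms: none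
Why: Sonogashira mono-coupling of excess trans-dichloroethene proceeds with retention of the E geometry.

**Side chain (steps 13–19)**

Step 13
Reactants: 18 3-methylenedihydrofuran-2(3H)-one (α-methylene-γ-butyrolactone)
Product: 19 (S)-3-methyldihydrofuran-2(3H)-one
Conditions: H2 (100 atm), Ru(OAc)2[(R)-BINAP] (0.5 mol %), CH2Cl2, 50 °C
Reagents that add atoms: none
Why: Noyori-type asymmetric hydrogenation of the exocyclic enoate, with the lactone carbonyl chelating ruthenium, sets the future C5′ stereocenter.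

Step 14
Reactants: 19 (S)-3-methyldihydrofuran-2(3H)-one
Product: 20 (3S)-3-methyltetrahydrofuran-2-ol (anomer mixture)
Conditions: i-Bu2AlH (1.1 equiv), CH2Cl2, −78 °C; aq. work-up
Reagents that add atoms: none
Why: Low-temperature half-reduction of the γ-lactone stops at the aluminium hemiacetal and gives the lactol with the α-stereocenter intact.

Step 15
Reactants: 20 (3S)-3-methyltetrahydrofuran-2-ol
Product: 21 (S)-3-methylpent-4-yn-1-ol
Conditions: dimethyl (1-diazo-2-oxopropyl)phosphonate, K2CO3, MeOH, 0 °C to rt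
Reagents that add atoms: Ohira–Bestmann reagent CC(=O)C(=[N+]=[N-])P(=O)(OC)OC
Why: Seyferth–Gilbert homologation (Ohira–Bestmann variant) converts the lactol, a masked aldehyde, into the terminal alkyne under mild base that leaves the α-methyl centre essentially unchanged.

Step 16
Reactants: 21 (S)-3-methylpent-4-yn-1-ol
Product: 22 (S)-tert-butyldimethyl[(3-methylpent-4-yn-1-yl)oxy]silane
Conditions: TBSCl, imidazole, DMF, rt
Reagents that add atoms: tert-butyldimethylsilyl chloride CC(C)(C)[Si](C)(C)Cl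
Why: Standard silyl protection of the primary alcohol before organometallic steps.

Step 17
Reactants: 22 (S)-tert-butyldimethyl[(3-methylpent-4-yn-1-yl)oxy]silane
Product: 24 (S)-tert-butyldimethyl[(3-methylhex-4-yn-1-yl)oxy]silane, via lithium acetylide 23 (not isolated)
Conditions: n-BuLi, THF, −78 °C; then MeI, −78 °C to rt
Reagents that add atoms: iodomethane CI
Why: Acetylide alkylation with the unhindered electrophile MeI installs the methyl that becomes the C3′ methyl.

Step 18
Reactants: 24 (S)-tert-butyldimethyl[(3-methylhex-4-yn-1-yl)oxy]silane; 17 (E)-(4-chlorobut-3-en-1-yn-1-yl)trimethylsilane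
Product: 27 tert-butyl{[(3S,4E,6E)-3,5-dimethyl-9-(trimethylsilyl)nona-4,6-dien-8-yn-1-yl]oxy}dimethylsilane, via alkenylzirconocene chloride 25 (not isolated), via alkenylzinc chloride 26 (not isolated)
Conditions: Cp2Zr(H)Cl (1.2 equiv), THF, 50 °C; then ZnCl2, 17 (1.4 equiv), Pd(P(t-Bu)3)2 (3 mol %), THF/NMP, 50 °C
Reagents that add atoms: none
Why: Syn-hydrozirconation with thermodynamic regiocontrol puts zirconium on the methyl-bearing carbon and fixes the (E)-trisubstituted alkene, and Zr-to-Zn transmetalation followed by Negishi coupling joins it to the chloroenyne with retention at both alkenes.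

Step 19
Reactants: 27 tert-butyl{[(3S,4E,6E)-3,5-dimethyl-9-(trimethylsilyl)nona-4,6-dien-8-yn-1-yl]oxy}dimethylsilane
Product: 28 tert-butyl{[(3S,4E,6E)-3,5-dimethylnona-4,6-dien-8-yn-1-yl]oxy}dimethylsilane
Conditions: K2CO3 (cat.), MeOH, rt
Reagents that add atoms: none
Why: Methanolysis cleaves the C(sp)–Si bond selectively and leaves the TBS ether in place (protodesilylation).

**Union and end-game (steps 20–21)**

Step 20
Reactants: 14 (3aR,4S,7aR)-6-chloro-4-(hydroxymethyl)-2,2,7a-trimethyl-7-oxo-3a,4,7,7a-tetrahydrobenzo[d][1,3]dioxol-5-yl trifluoromethanesulfonate; 28 tert-butyl{[(3S,4E,6E)-3,5-dimethylnona-4,6-dien-8-yn-1-yl]oxy}dimethylsilane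
Product: 30 (7R,8R,8aS)-3-[(1E,3E,5S)-7-(tert-butyldimethylsilyloxy)-3,5-dimethylhepta-1,3-dien-1-yl]-5-chloro-7,8-(isopropylidenedioxy)-7-methyl-8,8a-dihydro-1H-isochromen-6(7H)-one, via hydroxy enynone 29 (not isolated)
Conditions: Pd(PPh3)4 (5 mol %), CuI (10 mol %), i-Pr2NEt (3 equiv), 28 (1.2 equiv), degassed THF, rt, 3 h; then 45 °C
Reagents that add atoms: none
Why: Proposed new method: a Pd/Cu alkynylative oxa-annulation in which zerovalent palladium inserts into the C–OTf bond of the β-triflyloxy-α-chloroenone (much faster than into the vinylic C–Cl bond), the copper acetylide of 28 transmetalates and reductive elimination forges C4a–C4, after which the alkyne carbon C3 of the resulting enynone is the δ-position of a doubly vinylogous acceptor, so the neighbouring C1 hydroxyl (activated by the amine and by CuI coordination to the alkyne) adds 6-endo-dig as an oxa-1,6-addition and protonation at C4 gives the dienol ether of ring B; the closest known chemistry is the domino Sonogashira/heteroannulation of o-halophenols, o-halobenzoic acids and β-halo-enoic acids and the stepwise Sonogashira then gold cycloisomerisation used for azaphilone cores, neither shown for a γ-hydroxymethyl β-triflyloxy enone.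

Step 21
Reactants: 30 (7R,8R,8aS)-3-[(1E,3E,5S)-7-(tert-butyldimethylsilyloxy)-3,5-dimethylhepta-1,3-dien-1-yl]-5-chloro-7,8-(isopropylidenedioxy)-7-methyl-8,8a-dihydro-1H-isochromen-6(7H)-one
Product: 31 (7R,8R,8aS)-5-chloro-7,8-dihydroxy-3-[(1E,3E,5S)-7-hydroxy-3,5-dimethylhepta-1,3-dien-1-yl]-7-methyl-8,8a-dihydro-1H-isochromen-6(7H)-one (target)
Conditions: TFA/H2O (9:1), 0 °C, 30 min; then aq. NaHCO3
Reagents that add atoms: none
Why: Global acid deprotection hydrolyses the dioxolane and the primary TBS ether in one operation, while the vinylogous ester (dienol ether conjugated to the chloroenone) resists hydrolysis and no stereocenter is involved.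

**Compound list**
1 | ethanol | CCO | starting material
2 | 4-vinyl-1,3-dioxolan-2-one (racemic) | C=CC1COC(=O)O1 | starting material
3 | (2R,3R)-2-vinylbutane-1,3-diol | C=C[C@@H]([C@@H](C)O)CO | intermediate
4 | methacryloyl chloride | CC(=C)C(Cl)=O | starting material
5 | (2R,3R)-3-hydroxy-2-vinylbutyl 2-methylprop-2-enoate | C=C[C@@H]([C@@H](C)O)COC(=O)C(C)=C | intermediate
6 | (2R,3R)-3-(triethylsilyloxy)-2-vinylbutyl 2-methylprop-2-enoate | C=C[C@@H]([C@@H](C)O[Si](CC)(CC)CC)COC(=O)C(C)=C | intermediate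
7 | (5R)-3-methyl-5-[(1R)-1-(triethylsilyloxy)ethyl]-5,6-dihydro-2H-pyran-2-one | CC1=C[C@@H]([C@@H](C)O[Si](CC)(CC)CC)COC1=O | intermediate
8 | (3R,4R,5S)-3,4-dihydroxy-3-methyl-5-[(1R)-1-(triethylsilyloxy)ethyl]tetrahydro-2H-pyran-2-one | O=C1OC[C@H]([C@@H](C)O[Si](CC)(CC)CC)[C@@H](O)[C@@]1(C)O | intermediate
9 | (3aR,7S,7aR)-2,2,3a-trimethyl-7-[(1R)-1-(triethylsilyloxy)ethyl]tetrahydro-4H-[1,3]dioxolo[4,5-c]pyran-4-one | O=C1OC[C@H]([C@@H](C)O[Si](CC)(CC)CC)[C@H]2OC(C)(C)O[C@@]12C | intermediate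
10 | (3aR,7R,7aR)-7-[(1R)-1-hydroxyethyl]-2,2,3a-trimethyltetrahydro-4H-[1,3]dioxolo[4,5-c]pyran-4-one | O=C1OC[C@H]([C@@H](C)O)[C@H]2OC(C)(C)O[C@@]12C | intermediate
11 | (3aR,7S,7aR)-7-acetyl-2,2,3a-trimethyltetrahydro-4H-[1,3]dioxolo[4,5-c]pyran-4-one | O=C1OC[C@H](C(C)=O)[C@H]2OC(C)(C)O[C@@]12C | intermediate
12 | (3aR,7S,7aR)-7-(hydroxymethyl)-2,2,3a-trimethyltetrahydrobenzo[d][1,3]dioxole-4,6-dione | O=C1CC(=O)[C@]2(C)OC(C)(C)O[C@@H]2[C@@H]1CO | intermediate
13 | (3aR,7S,7aR)-5-chloro-6-hydroxy-7-(hydroxymethyl)-2,2,3a-trimethyl-7,7a-dihydrobenzo[d][1,3]dioxol-4(3aH)-one (enol form of the 2-chloro-1,3-dione) | OC1=C(Cl)C(=O)[C@]2(C)OC(C)(C)O[C@@H]2[C@@H]1CO | intermediate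
14 | (3aR,4S,7aR)-6-chloro-4-(hydroxymethyl)-2,2,7a-trimethyl-7-oxo-3a,4,7,7a-tetrahydrobenzo[d][1,3]dioxol-5-yl trifluoromethanesulfonate | O=S(=O)(OC1=C(Cl)C(=O)[C@]2(C)OC(C)(C)O[C@@H]2[C@@H]1CO)C(F)(F)F | intermediate
15 | (E)-1,2-dichloroethene | Cl/C=C/Cl | starting material
16 | ethynyltrimethylsilane | C#C[Si](C)(C)C | starting material
17 | (E)-(4-chlorobut-3-en-1-yn-1-yl)trimethylsilane | C[Si](C)(C)C#C/C=C/Cl | intermediate
18 | 3-methylenedihydrofuran-2(3H)-one | C=C1CCOC1=O | starting material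
19 | (S)-3-methyldihydrofuran-2(3H)-one | C[C@H]1CCOC1=O | intermediate
20 | (3S)-3-methyltetrahydrofuran-2-ol (anomer mixture) | C[C@H]1CCOC1O | intermediate
21 | (S)-3-methylpent-4-yn-1-ol | C#C[C@@H](C)CCO | intermediate
22 | (S)-tert-butyldimethyl[(3-methylpent-4-yn-1-yl)oxy]silane | C#C[C@@H](C)CCO[Si](C)(C)C(C)(C)C | intermediate
23 | lithium acetylide of 22 | [Li]C#C[C@@H](C)CCO[Si](C)(C)C(C)(C)C | intermediate (not isolated)
24 | (S)-tert-butyldimethyl[(3-methylhex-4-yn-1-yl)oxy]silane | CC#C[C@@H](C)CCO[Si](C)(C)C(C)(C)C | intermediate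
25 | chlorobis(cyclopentadienyl)[(2E,4S)-6-(tert-butyldimethylsilyloxy)-4-methylhex-2-en-2-yl]zirconium | C/C(=C\[C@@H](C)CCO[Si](C)(C)C(C)(C)C)[Zr](Cl)(C1C=CC=C1)C1C=CC=C1 | intermediate (not isolated)
26 | [(2E,4S)-6-(tert-butyldimethylsilyloxy)-4-methylhex-2-en-2-yl]zinc chloride | C/C([Zn]Cl)=C\[C@@H](C)CCO[Si](C)(C)C(C)(C)C | intermediate (not isolated)
27 | tert-butyl{[(3S,4E,6E)-3,5-dimethyl-9-(trimethylsilyl)nona-4,6-dien-8-yn-1-yl]oxy}dimethylsilane | C[Si](C)(C)C#C/C=C/C(C)=C/[C@@H](C)CCO[Si](C)(C)C(C)(C)C | intermediate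
28 | tert-butyl{[(3S,4E,6E)-3,5-dimethylnona-4,6-dien-8-yn-1-yl]oxy}dimethylsilane | C#C/C=C/C(C)=C/[C@@H](C)CCO[Si](C)(C)C(C)(C)C | intermediate
29 | (3aR,7S,7aR)-6-[(3E,5E,7S)-9-(tert-butyldimethylsilyloxy)-5,7-dimethylnona-3,5-dien-1-yn-1-yl]-5-chloro-7-(hydroxymethyl)-2,2,3a-trimethyl-7,7a-dihydrobenzo[d][1,3]dioxol-4(3aH)-one (hydroxy enynone) | CC(/C=C/C#CC1=C(Cl)C(=O)[C@]2(C)OC(C)(C)O[C@@H]2[C@@H]1CO)=C\[C@@H](C)CCO[Si](C)(C)C(C)(C)C | intermediate (not isolated)
30 | (7R,8R,8aS)-3-[(1E,3E,5S)-7-(tert-butyldimethylsilyloxy)-3,5-dimethylhepta-1,3-dien-1-yl]-5-chloro-7,8-(isopropylidenedioxy)-7-methyl-8,8a-dihydro-1H-isochromen-6(7H)-one | CC(/C=C/C1=CC2=C(Cl)C(=O)[C@]3(C)OC(C)(C)O[C@@H]3[C@@H]2CO1)=C\[C@@H](C)CCO[Si](C)(C)C(C)(C)C | intermediate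
31 | (7R,8R,8aS)-5-chloro-7,8-dihydroxy-3-[(1E,3E,5S)-7-hydroxy-3,5-dimethylhepta-1,3-dien-1-yl]-7-methyl-8,8a-dihydro-1H-isochromen-6(7H)-one | CC(/C=C/C1=CC2=C(Cl)C(=O)[C@](C)(O)[C@H](O)[C@@H]2CO1)=C\[C@@H](C)CCO | target

**Step count and risks**
Total step count: 21 (core 11, linchpin 1, side chain 7, union and deprotection 2).
Longest linear sequence: 13 steps (steps 1–11, 20, 21), which is 13/21 of the total.

Three steps most likely to fail:

1. Step 20 (the proposed new annulation). Possible failures are incomplete or 5-exo ring closure, amine attack on the vinylogous triflate, and alkyne homocoupling. Fallback with known chemistry, with coupling and ring closure decoupled: starting from 14, the hydroxyl is silylated (TESOTf, 2,6-lutidine, −78 °C) to the O-triethylsilyl triflate F1. A conventional Sonogashira coupling with 28 (Pd(PPh3)4, CuI, Et3N, THF, rt) gives the silylated enynone F2. HF·pyridine/pyridine then unmasks the primary hydroxyl to give 29, now isolated, and ring B is closed by gold-catalysed 6-endo-dig cycloisomerisation (AuCl3, 5 mol %, CH2Cl2), as used for azaphilone cores. The sequence rejoins the route at 30.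

2. Step 9 (transannular Claisen). The bridged transition state may be slow, and enolisation at C8a would lead to β-elimination of the acetonide oxygen. Fallback that removes the transannular constraint: starting from 9, aminolysis (MeNH(OMe)·HCl, AlMe3, CH2Cl2) opens the lactone to the hydroxy Weinreb amide F3. TBSCl/imidazole gives the bis-silyl ether F4, and PPTS/MeOH at 0 °C removes only the secondary TES group to give the alcohol F5. Dess–Martin oxidation gives the methyl ketone F6, and LiN(SiMe3)2 at −78 °C effects an ordinary 6-exo acylation of the methyl ketone enolate by the Weinreb amide to give the silyl-protected dione F7. HF·pyridine returns the route to 12.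

3. Step 21 (acid deprotection of the finished dienol ether and α-ketol). Possible failures are hydration or isomerisation of the conjugated system, or an α-ketol shift. Fallback that changes the protecting-group plan so that the last step uses fluoride: starting from 13, the acetonide is hydrolysed at this robust stage (TFA/H2O, rt) to the tetrol F8, which is triflated as in step 11 to the triflate F9. Annulation with 28 under the step 20 conditions runs through the non-isolated triol enynone F10; the C8 hydroxyl cannot compete because its 6-endo closure would give a bridged ring with a bridgehead alkene. This gives the target TBS ether F11, and HF·pyridine/pyridine in THF then gives 31 directly.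

**Further compounds**
F1 | step 20 | (3aR,4S,7aR)-6-chloro-2,2,7a-trimethyl-7-oxo-4-[(triethylsilyloxy)methyl]-3a,4,7,7a-tetrahydrobenzo[d][1,3]dioxol-5-yl trifluoromethanesulfonate | O=S(=O)(OC1=C(Cl)C(=O)[C@]2(C)OC(C)(C)O[C@@H]2[C@@H]1CO[Si](CC)(CC)CC)C(F)(F)F
F2 | step 20 | O-triethylsilyl ether of 29 | CC(/C=C/C#CC1=C(Cl)C(=O)[C@]2(C)OC(C)(C)O[C@@H]2[C@@H]1CO[Si](CC)(CC)CC)=C\[C@@H](C)CCO[Si](C)(C)C(C)(C)C
F3 | step 9 | (4R,5R)-5-[(2S,3R)-1-hydroxy-3-(triethylsilyloxy)butan-2-yl]-N-methoxy-N,2,2,4-tetramethyl-1,3-dioxolane-4-carboxamide | CON(C)C(=O)[C@]1(C)OC(C)(C)O[C@@H]1[C@@H]([C@@H](C)O[Si](CC)(CC)CC)CO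
F4 | step 9 | (4R,5R)-5-[(2S,3R)-1-(tert-butyldimethylsilyloxy)-3-(triethylsilyloxy)butan-2-yl]-N-methoxy-N,2,2,4-tetramethyl-1,3-dioxolane-4-carboxamide | CON(C)C(=O)[C@]1(C)OC(C)(C)O[C@@H]1[C@@H]([C@@H](C)O[Si](CC)(CC)CC)CO[Si](C)(C)C(C)(C)C
F5 | step 9 | (4R,5R)-5-[(2R,3R)-1-(tert-butyldimethylsilyloxy)-3-hydroxybutan-2-yl]-N-methoxy-N,2,2,4-tetramethyl-1,3-dioxolane-4-carboxamide | CON(C)C(=O)[C@]1(C)OC(C)(C)O[C@@H]1[C@@H]([C@@H](C)O)CO[Si](C)(C)C(C)(C)C
F6 | step 9 | (4R,5R)-5-[(2S)-1-(tert-butyldimethylsilyloxy)-3-oxobutan-2-yl]-N-methoxy-N,2,2,4-tetramethyl-1,3-dioxolane-4-carboxamide | CON(C)C(=O)[C@]1(C)OC(C)(C)O[C@@H]1[C@@H](C(C)=O)CO[Si](C)(C)C(C)(C)C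
F7 | step 9 | (3aR,7S,7aR)-7-[(tert-butyldimethylsilyloxy)methyl]-2,2,3a-trimethyltetrahydrobenzo[d][1,3]dioxole-4,6-dione | O=C1CC(=O)[C@]2(C)OC(C)(C)O[C@@H]2[C@@H]1CO[Si](C)(C)C(C)(C)C
F8 | step 21 | (4S,5R,6R)-2-chloro-3,5,6-trihydroxy-4-(hydroxymethyl)-6-methylcyclohex-2-en-1-one (enol form) | OC1=C(Cl)C(=O)[C@](C)(O)[C@H](O)[C@@H]1CO
F9 | step 21 | (4R,5R,6S)-2-chloro-4,5-dihydroxy-6-(hydroxymethyl)-4-methyl-3-oxocyclohex-1-en-1-yl trifluoromethanesulfonate | O=S(=O)(OC1=C(Cl)C(=O)[C@](C)(O)[C@H](O)[C@@H]1CO)C(F)(F)F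
F10 | step 21 | (4S,5R,6R)-3-[(3E,5E,7S)-9-(tert-butyldimethylsilyloxy)-5,7-dimethylnona-3,5-dien-1-yn-1-yl]-2-chloro-5,6-dihydroxy-4-(hydroxymethyl)-6-methylcyclohex-2-en-1-one (not isolated) | CC(/C=C/C#CC1=C(Cl)C(=O)[C@](C)(O)[C@H](O)[C@@H]1CO)=C\[C@@H](C)CCO[Si](C)(C)C(C)(C)C
F11 | step 21 | (7R,8R,8aS)-3-[(1E,3E,5S)-7-(tert-butyldimethylsilyloxy)-3,5-dimethylhepta-1,3-dien-1-yl]-5-chloro-7,8-dihydroxy-7-methyl-8,8a-dihydro-1H-isochromen-6(7H)-one | CC(/C=C/C1=CC2=C(Cl)C(=O)[C@](C)(O)[C@H](O)[C@@H]2CO1)=C\[C@@H](C)CCO[Si](C)(C)C(C)(C)C
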